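## The problem

Target 14 (CNP0294928.1) is a (2S)-flavanone. It is a chroman-4-one in which ring C is fused to ring A and carries the catechol ring B at C2. The rings are held together by the O1–C2 ether bond, the C2–C1' bond and the C4–C4a aryl ketone bond. C2 is the only stereocentre, so nothing in the molecule can relay chirality to it and a catalyst or reagent must set it. It is also fragile. Base opens ring C to the chalcone by β-elimination of the ring A phenoxide, and acid can ionise O1–C2 through a ring B quinone methide once the 4'-hydroxyl is free. Ring A is a fully differentiated phloroglucinol: O1 is the ring ether, the 5-hydroxyl is free and chelated to the ketone, and O7 is methylated. The prenyl group sits at C8 between O1 and the 7-methoxyl and not at C6, so three oxygens of similar reactivity must be told apart. The prenyl group will not survive strong acid (hydration, hydrohalogenation), hydrogenation or oxidants that attack its benzylic, allylic CH2. The catechol is oxidised easily. The feature that opens the route is that ring B with its 4'-hydroxyl and C2–C3 is a para-hydroxystyrene, while C4, C4a, C8a and O1 are the atoms of a salicylaldehyde. The heterodiene O1=C8a–C4a=C4 (an ortho-quinone methide) can therefore take up the vinyl group C2=C3, forming O1–C2 and C3–C4 together. If C4 carries a methoxyl in that quinone methide it arrives at the alcohol oxidation level, one oxidation from the ketone.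

## Retrosynthesis

**Protecting groups (14 to 13).** No skeletal bond is cut. Target 14 is traced to flavanone 13, its 5-O-methoxymethyl ether 3',4'-diacetate. The methoxymethyl group is the mark that earlier distinguishes the two ortho oxygens of ring A. The acetates keep ring B electron-poor and safe from oxidation during the C4 adjustments. All three groups leave under acidic methanolysis. Basic unmasking is excluded because base scrambles C2 through the chalcone. The forward step must cleave one aryl acetal and two aryl esters without adding across the prenyl alkene.

**Oxidation level of C4 (13 to 12 to 11 to 10).** The C4 carbonyl of 13 is traced to the secondary alcohol 12, and 12 to the C4 methyl ether 11 by exchanging OMe for OH. Compound 11 is the diacetate of catechol 10. The neighbouring option, a flavan with CH2 at C4 oxidised late, would set C4–H against the prenyl CH2 and C2–H. An oxygen at C4 from the start avoids that contest. C4 of 11 is benzylic to a ring with two ortho oxygens and one para oxygen, so its methoxyl should exchange with water under very mild acid. The forward steps require that the C4 cation takes up water faster than it loses H3 or alkylates a second ring A. They also require that ring B is already acetylated, so that O1–C2 cannot ionise.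

**Ring C (10 to 5 and 7, with 8).** The bonds O1–C2 and C3–C4 are cut together. This divides 10 into salicylaldehyde 5, 4-vinylcatechol 7 and trimethyl orthoformate 8, which supplies the C4 methoxyl through the dimethyl acetal 9. Three neighbouring cuts were weighed:
- O1–C2 alone (oxa-Michael closure of a chalcone) is reversible and hard to make enantioselective without an extra activating group.
- C2–C1' (conjugate arylation of a chromone) needs the whole ring A chromone first.
- C4–C4a needs a chiral aryloxy acid first.

The double cut removes ring C and both stereocentres in one step and leaves two benzene derivatives of fifteen and eight carbons. It asks for face selectivity at C2 from a chiral Brønsted acid, a single free phenol in 5 so that only one quinone methide can form, and acidity low enough to spare the prenyl group beside that phenol.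

**Ring A (5 to 4 to 3 to 1 and 2).** Three bonds are cut in turn: the O–CH2OMe bond of 5, the 4-O–CH3 bond of 4 and the aryl–prenyl C–C bond of 3. This leads to 2,4,6-trihydroxybenzaldehyde 1 and prenyl bromide 2. C-Prenylation comes first because the two nucleophilic ring carbons of symmetric 1 are equivalent, so no regiochemical question arises. With the prenyl group in place the three hydroxyls are graded:
- the para hydroxyl is the most acidic and unchelated, and takes the methyl group;
- the ortho hydroxyl with an open flank takes the methoxymethyl group;
- the ortho hydroxyl wedged between formyl and prenyl remains free, and this is the one that must become O1.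

The forward steps depend on that grading and nothing else.

**Styrene (7 to 6).** The C–CO2H bond is cut. Compound 7 polymerises on storage, so it is made from caffeic acid 6 by decarboxylation just before use. Both phenols stay free because the 4'-hydroxyl is needed in the key step.

## Roads not taken

**Alternative 1:** Ring A is made last by cutting C4a–C5 and C8–C8a.
- *Forward key step.* The 1,3-dioxygenated silyl ketene acetal diene A3, which carries the prenyl chain at its nucleophilic terminus, would add to the C5=C6 bond of the (S)-sulfinyl dihydropyranone A2. Loss of the sulfinyl group as a sulfenic acid and of methanol would aromatise ring A and give A1, the 3',4'-bis(methoxymethyl) ether of 14.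
- *Merits.* C2 is fixed beforehand by the established catalytic asymmetric hetero-Diels–Alder route to 2-aryl dihydropyranones. Every ring A substituent is written into A3, so no phenol has to be told from another. A1 already holds the ketone and the free 5-hydroxyl and is one deprotection from 14.
- *Weak points.* The double bond of A2 is that of a vinylogous ester, a poor dienophile even with the sulfinyl group. A3 reacts at a substituted terminus. It must be made by γ-deprotonation beside the doubly allylic CH2 of the prenyl chain, which invites conjugated triene isomers. Before aromatisation the adduct holds C2 β to a ketone, so heating may open the ring and lose the stereocentre. A2 and A3 each need several steps.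
- *Comparison.* This road is better than the chosen one in regiocontrol of ring A and in having no late redox adjustment. The chosen plan relies on graded phenol reactivity in steps 2 and 3 and needs three steps to turn C4–OMe into C=O. Against that it sets a shorter, convergent route from two simple aromatic partners and a cycloaddition whose partners are polarity-matched.

**Alternative 2:** The cut is C2–C3.
- *Forward key step.* The diazoketone A5, with ring B attached as an ortho benzyl ether, would be decomposed by Rh2(PTTL)4 of the handedness that delivers the 2S product. The divalent rhodium carbene at C3 would insert into one enantiotopic benzylic C–H bond and give the tris-silyl flavanone A4.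
- *Merits.* The ketone is present from the start, the stereocentre is made late from an achiral ether, and only desilylation remains.
- *Weak points.* The carbene is of the acceptor-only kind, the least selective class. The ether oxygen sits where a five-membered oxonium ylide can form, and a Stevens [1,2]-benzyl shift to a 2-benzylbenzofuranone should outrun a six-membered C–H insertion. The prenyl alkene and both electron-rich rings are open to cyclopropanation and Buchner reaction. High selectivity with this catalyst family is documented for five-membered ring closure of aryl diazoacetates, not for this ring size. A5 itself needs benzylation of a hindered chelated phenol and a diazoketone from a 2,6-disubstituted benzoyl unit. Fluoride removal of three silyl ethers from A4 is basic, which endangers C2.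
- *Comparison.* If the insertion worked, this road would be shorter after ring closure, one step against four. The chosen plan sets against this that its bond formation has no faster intramolecular competitor and that its later steps are routine.

**Alternative 3:** The cut is C4–C4a.
- *Forward key step.* The (S)-aryloxy acid A7, as its acid chloride or mixed trifluoroacetic anhydride, would acylate the one free position ortho to the ether oxygen and give A6, the 5-O-methyl 3',4'-diacetate of 14.
- *Merits.* The chemistry is classical. The site of acylation cannot be wrong because the other ortho position carries the prenyl group. The ketone is formed directly.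
- *Weak points.* A7 is a β-aryloxy acid, so activation invites β-elimination of the phenoxide and re-addition, which racemises C2. The acylating acid meets the prenyl alkene. Making the hindered benzylic aryl ether with inversion risks ionisation at an electron-rich benzylic carbon. A6 ends with a 5-methoxyl, so a chelation-controlled demethylation by a boron or aluminium halide is needed at the close, which is harsh for the prenyl group and able to open the flavanone.
- *Comparison.* Ring closure here is more certain than the chosen key step, which is new in its enantioselective form. The chosen plan sets against this a weak, catalytic acid in the ring-forming step and protecting groups that leave under gentle conditions without a final demethylation.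

Key step: step 5

Assumption: the (R) antipode of the phosphoric acid is written as the one that leads to the 2S series; the sense of induction cannot be derived from structure alone, and the (S) acid is used if it proves opposite.

## Route

Step 1
Reactants: 1 2,4,6-trihydroxybenzaldehyde; 2 prenyl bromide (1-bromo-3-methylbut-2-ene)
Product: 3 2,4,6-trihydroxy-3-(3-methylbut-2-en-1-yl)benzaldehyde
Conditions: DBU, THF, 0 °C to rt, 2 as limiting reagent
Reagents that add atoms: none
Why: C-Alkylation of a phloroglucinol phenoxide (the ring carbon of the ambident anion attacks the soft allylic bromide and the dienone re-aromatises); the two free ring carbons of 1 are equivalent, so only one mono-C-prenyl product can form, and keeping 2 limiting holds back double prenylation.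

Step 2
Reactants: 3 2,4,6-trihydroxy-3-(3-methylbut-2-en-1-yl)benzaldehyde
Product: 4 2,6-dihydroxy-4-methoxy-3-(3-methylbut-2-en-1-yl)benzaldehyde
Conditions: Me2SO4 (1.0 equiv), K2CO3 (1.0 equiv), acetone, rt
Reagents that add atoms: dimethyl sulfate, COS(=O)(=O)OC
Why: Williamson etherification under substrate control: the hydroxyl para to the formyl group is the most acidic (a vinylogous carboxylic acid) and is not held in a hydrogen bond to the carbonyl, so one equivalent of base and of a hard methylating agent should methylate it in preference to the ortho hydroxyls and to ring carbon.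

Step 3
Reactants: 4 2,6-dihydroxy-4-methoxy-3-(3-methylbut-2-en-1-yl)benzaldehyde
Product: 5 2-hydroxy-4-methoxy-6-(methoxymethoxy)-3-(3-methylbut-2-en-1-yl)benzaldehyde
Conditions: MOMCl (1.1 equiv), i-Pr2NEt, CH2Cl2, 0 °C
Reagents that add atoms: chloromethyl methyl ether, COCCl
Why: O-Methoxymethylation (Williamson type) of the more accessible ortho hydroxyl: the hydroxyl between formyl and prenyl is the more hindered and should be the one held in the hydrogen bond to the carbonyl, so the open-flanked hydroxyl reacts. After one alkylation the remaining hydroxyl is fully chelated, which should stop the reaction at the mono-ether.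

Step 4
Reactants: 6 caffeic acid
Product: 7 4-vinylcatechol (4-ethenylbenzene-1,2-diol)
Conditions: Et3N, DMF, 100 °C, N2; solution used at once
Reagents that add atoms: none
Why: Base-assisted thermal decarboxylation of a 4-hydroxycinnamic acid: the phenoxide tautomerises to a quinone methide that is a vinylogous β-keto acid and loses CO2. Compound 7 polymerises readily and is carried forward as a cold, fresh solution.

Step 5
Reactants: 5 2-hydroxy-4-methoxy-6-(methoxymethoxy)-3-(3-methylbut-2-en-1-yl)benzaldehyde; 8 trimethyl orthoformate; 7 4-vinylcatechol
Product: 10 (2S,4S)-2-(3,4-dihydroxyphenyl)-4,7-dimethoxy-5-(methoxymethoxy)-8-(3-methylbut-2-en-1-yl)chromane (2,4-cis), via dimethyl acetal 9 (not isolated)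
Conditions: 8 (1.2 equiv), (R)-3,3'-bis(2,4,6-triisopropylphenyl)-1,1'-binaphthyl-2,2'-diyl hydrogen phosphate (10 mol%), 5 Å MS, CH2Cl2, rt; then 7, −30 to 0 °C
Reagents that add atoms: none
Why: Proposed new method: acid-catalysed exchange with 8 should turn the aldehyde into acetal 9, which the chiral acid ionises with loss of methanol to a hydrogen-bonded 4-methoxy ortho-quinone methide (an aryl oxocarbenium phosphate ion pair); the electron-rich terminal carbon of 7 then attacks the methide carbon to form C3–C4 and the phenol oxygen captures the ring B benzylic cation (a para-quinone methide because of the 4'-hydroxyl) to form O1–C2, the closest known reactions being the achiral acid-promoted three-component chroman synthesis from salicylaldehydes, orthoformates and styrenes and the chiral phosphoric acid cycloadditions of ortho-quinone methides with hydroxystyrenes. Ring C closes in a six-membered inverse-demand oxa-[4+2] mode; if the addition is stepwise, the last event is a 6-exo-trig addition of the phenol oxygen to the exocyclic C2=C1' bond. C2 is set by the catalyst: the phosphoryl oxygen should hold the 4'-hydroxyl of 7 and the acidic P–OH the quinone methide oxygen, so that one face of the alkene is presented inside the pocket of the 2,4,6-triisopropylphenyl groups. C4 follows from the endo placement of the aryl group, which gives the 2,4-cis adduct; this centre is erased in step 8, so its ratio is of no consequence. Regiochemistry follows from polarity (nucleophilic alkene terminus to electrophilic C4) and from the methoxymethyl ether, which leaves only the hydroxyl next to the prenyl group free to become O1. The step needs enantioface selectivity at C2 and chemoselectivity for the acetal over the prenyl alkene; the weak catalytic acid and low temperature should leave the prenyl group and the methoxymethyl ether untouched. The orthoformate is consumed before 7 is added so that the catechol is not tied up as a cyclic orthoester.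

Step 6
Reactants: 10 (2S,4S)-2-(3,4-dihydroxyphenyl)-4,7-dimethoxy-5-(methoxymethoxy)-8-(3-methylbut-2-en-1-yl)chromane
Product: 11 (2S,4S)-2-(3,4-diacetoxyphenyl)-4,7-dimethoxy-5-(methoxymethoxy)-8-(3-methylbut-2-en-1-yl)chromane
Conditions: Ac2O, pyridine, DMAP (cat.), CH2Cl2, 0 °C
Reagents that add atoms: acetic anhydride, CC(=O)OC(C)=O
Why: Base-catalysed O-acylation of the two phenols; the acetates make ring B electron-poor so that O1–C2 can no longer ionise through a para-quinone methide in the acidic steps, and they protect the catechol from MnO2. C2 and C4 are not touched.

Step 7
Reactants: 11 (2S,4S)-2-(3,4-diacetoxyphenyl)-4,7-dimethoxy-5-(methoxymethoxy)-8-(3-methylbut-2-en-1-yl)chromane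
Product: 12 (2S)-2-(3,4-diacetoxyphenyl)-7-methoxy-5-(methoxymethoxy)-8-(3-methylbut-2-en-1-yl)chroman-4-ol (both C4 epimers)
Conditions: PPTS (cat.), THF/H2O (3:1), rt; product used crude
Reagents that add atoms: water, O
Why: SN1 solvolysis of a benzylic ether: C4 is attached to a ring carbon with two ortho oxygens and one para oxygen, so weak acid should ionise C4–OMe and water in large excess captures the cation. The configuration at C4 is lost but irrelevant, and C2 is not involved because the acetylated ring B cannot support a cation; aryl acetates and the methoxymethyl ether are stable to a pyridinium acid at room temperature.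

Step 8
Reactants: 12 (2S)-2-(3,4-diacetoxyphenyl)-7-methoxy-5-(methoxymethoxy)-8-(3-methylbut-2-en-1-yl)chroman-4-ol
Product: 13 (2S)-2-(3,4-diacetoxyphenyl)-7-methoxy-5-(methoxymethoxy)-8-(3-methylbut-2-en-1-yl)chroman-4-one
Conditions: activated MnO2 (excess), CH2Cl2, rt
Reagents that add atoms: none
Why: Oxidation of an electron-rich secondary benzylic alcohol to the aryl ketone on the MnO2 surface under neutral conditions; the prenyl alkene, the acetates and the acetal are inert to MnO2, and removal of the C4 stereocentre leaves C2 (S) as the only one.

Step 9
Reactants: 13 (2S)-2-(3,4-diacetoxyphenyl)-7-methoxy-5-(methoxymethoxy)-8-(3-methylbut-2-en-1-yl)chroman-4-one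
Product: 14 (2S)-2-(3,4-dihydroxyphenyl)-5-hydroxy-7-methoxy-8-(3-methylbut-2-en-1-yl)chroman-4-one (CNP0294928.1)
Conditions: HCl (1.25 M in MeOH), 40 °C
Reagents that add atoms: none
Why: Acid-catalysed acetal exchange removes the methoxymethyl group and acid-catalysed transesterification removes both aryl acetates. Acid is chosen over base because flavanones open to chalcones and lose C2 under base; the prenyl group has no free ortho hydroxyl to cyclise onto, so dilute HCl at mild temperature should leave it and C2 intact.

## Compound list

1 | 2,4,6-trihydroxybenzaldehyde | O=Cc1c(O)cc(O)cc1O | starting material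
2 | prenyl bromide (1-bromo-3-methylbut-2-ene) | CC(C)=CCBr | starting material
3 | 2,4,6-trihydroxy-3-(3-methylbut-2-en-1-yl)benzaldehyde | O=Cc1c(O)cc(O)c(CC=C(C)C)c1O | intermediate
4 | 2,6-dihydroxy-4-methoxy-3-(3-methylbut-2-en-1-yl)benzaldehyde | COc1cc(O)c(C=O)c(O)c1CC=C(C)C | intermediate
5 | 2-hydroxy-4-methoxy-6-(methoxymethoxy)-3-(3-methylbut-2-en-1-yl)benzaldehyde | COc1cc(OCOC)c(C=O)c(O)c1CC=C(C)C | intermediate
6 | caffeic acid ((E)-3-(3,4-dihydroxyphenyl)prop-2-enoic acid) | OC(=O)/C=C/c1ccc(O)c(O)c1 | starting material
7 | 4-vinylcatechol (4-ethenylbenzene-1,2-diol) | C=Cc1ccc(O)c(O)c1 | intermediate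
8 | trimethyl orthoformate | COC(OC)OC | starting material
9 | 6-(dimethoxymethyl)-3-methoxy-5-(methoxymethoxy)-2-(3-methylbut-2-en-1-yl)phenol (dimethyl acetal of 5, not isolated) | COc1cc(OCOC)c(C(OC)OC)c(O)c1CC=C(C)C | intermediate
10 | (2S,4S)-2-(3,4-dihydroxyphenyl)-4,7-dimethoxy-5-(methoxymethoxy)-8-(3-methylbut-2-en-1-yl)chromane (2,4-cis) | COc1cc(OCOC)c2c(c1CC=C(C)C)O[C@H](c1ccc(O)c(O)c1)C[C@@H]2OC | intermediate
11 | (2S,4S)-2-(3,4-diacetoxyphenyl)-4,7-dimethoxy-5-(methoxymethoxy)-8-(3-methylbut-2-en-1-yl)chromane | COc1cc(OCOC)c2c(c1CC=C(C)C)O[C@H](c1ccc(OC(C)=O)c(OC(C)=O)c1)C[C@@H]2OC | intermediate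
12 | (2S)-2-(3,4-diacetoxyphenyl)-7-methoxy-5-(methoxymethoxy)-8-(3-methylbut-2-en-1-yl)chroman-4-ol (C4 epimers, C4 not defined) | COc1cc(OCOC)c2c(c1CC=C(C)C)O[C@H](c1ccc(OC(C)=O)c(OC(C)=O)c1)CC2O | intermediate
13 | (2S)-2-(3,4-diacetoxyphenyl)-7-methoxy-5-(methoxymethoxy)-8-(3-methylbut-2-en-1-yl)chroman-4-one | COc1cc(OCOC)c2c(c1CC=C(C)C)O[C@H](c1ccc(OC(C)=O)c(OC(C)=O)c1)CC2=O | intermediate
14 | (2S)-2-(3,4-dihydroxyphenyl)-5-hydroxy-7-methoxy-8-(3-methylbut-2-en-1-yl)chroman-4-one (CNP0294928.1) | COc1cc(O)c2c(c1CC=C(C)C)O[C@H](c1ccc(O)c(O)c1)CC2=O | target

## Step count and least certain steps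

Total step count: 9. Longest linear sequence: 8 steps (steps 1, 2, 3, 5, 6, 7, 8, 9 from 1); the branch from 6 to 7 is one step.

**Step 5 (key step, proposed new method).**
- *What may go wrong.* The most likely failure is poor enantioface selection, because part of the reaction runs outside the chiral ion pair through a loosely bound oxocarbenium ion, or because O1–C2 of the 4'-hydroxy product ionises reversibly. Acetal formation may also be slow with so weak an acid, the styrene may oligomerise, and the product may re-ionise at C4 and be alkylated a second time. A stronger chiral acid of the same family would be the first change of conditions.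
- *Fallback (known chemistry; resolution instead of asymmetric catalysis).* It sets out from 5, 7 and 8 and rejoins the route at 13. The three-component cycloaddition is run in its known racemic form with an achiral acid (diphenyl hydrogen phosphate, CH2Cl2, 0 °C) to give the racemic 2,4-cis 4-methoxyflavan catechol F1. Acetylation as in step 6 should give the racemic diacetate F2, solvolysis as in step 7 the racemic flavan-4-ol F3, and MnO2 oxidation the racemic flavanone F4. F4 is then resolved by asymmetric transfer hydrogenation, a known kinetic resolution of racemic flavanones: RuCl(p-cymene)[(R,R)-TsDPEN], HCO2H/Et3N (5:2), EtOAc, rt, stopped near half conversion. By the usual model for this catalyst the 2R ketone should be reduced, anti to the aryl group, to the (2R,4R)-cis-flavan-4-ol F5. Unreacted 13 is then separated by chromatography. The (S,S) complex is used if the preference proves opposite. At most half of the material is carried on.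

**Step 3.**
- *What may go wrong.* Site selection between the two ortho hydroxyls may be insufficient, since the alkylating agent is small and very reactive. The ether would then sit on the oxygen meant for O1 and the key step would lead into the 6-prenyl series. Step 2 carries the related risk of methylating an ortho hydroxyl.
- *Fallback.* It sets out from 1 and rejoins the route at 5, and it replaces graded phenol reactivity by a rearrangement that fixes the regiochemistry.
  - Para-selective methylation of 1 (Me2SO4, K2CO3, acetone) gives symmetric 2,6-dihydroxy-4-methoxybenzaldehyde F6.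
  - Mono-methoxymethylation (MOMCl, i-Pr2NEt, CH2Cl2) gives 2-hydroxy-4-methoxy-6-(methoxymethoxy)benzaldehyde F7. The question of which ortho hydroxyl is protected cannot arise here.
  - CuCl2-catalysed O-alkylation with 3-chloro-3-methylbut-1-yne (DBU, MeCN, 0 °C) gives the 1,1-dimethylpropargyl ether F8.
  - Semihydrogenation (H2, Pd on CaCO3 poisoned with Pb(OAc)2, quinoline, EtOAc) gives the 1,1-dimethylallyl ether F9.
  - Aromatic Claisen rearrangement (N,N-diethylaniline, 150 °C) moves the allyl unit with inversion to the only free ortho carbon. This gives 5, with the liberated hydroxyl necessarily next to the prenyl group.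

**Step 7.**
- *What may go wrong.* The C4 cation may lose H3 to give a flav-3-ene, or alkylate C6 of a second molecule, instead of taking up water. Partial loss of the methoxymethyl ether would be harmless.
- *Fallback.* It sets out from 11 and rejoins the route at 13 without a new isolated compound. Oxidative cleavage of the benzylic methyl ether with DDQ (CH2Cl2/pH 7 buffer, 0 °C) abstracts hydride from C4–H, the most hydridic C–H bond because it is α to the methoxyl and benzylic to the trioxygenated ring. Water adds to the methoxy-oxocarbenium ion and the hemiketal collapses to ketone 13. This bypasses both the cation in protic acid and step 8.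

**Step 9.**
- *What may go wrong.* Ester cleavage may be incomplete at an acidity the prenyl alkene tolerates. If the acid is pushed, methanol or HCl may add across the prenyl double bond, and C2 may slowly epimerise by ring opening once the 4'-hydroxyl is free.
- *Fallback.* It sets out from 13 and rejoins the route at 14, unmasking in two orthogonal stages without protic mineral acid. Near-neutral cleavage of the aryl acetates (NH4OAc, MeOH/H2O, rt) gives (2S)-2-(3,4-dihydroxyphenyl)-7-methoxy-5-(methoxymethoxy)-8-(3-methylbut-2-en-1-yl)chroman-4-one F10. The chelation-activated 5-O-methoxymethyl ether is then removed with ZnBr2 and propane-1-thiol (CH2Cl2, 0 °C) to give 14.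

## Further compounds

F1 | step 5 | racemic (2S,4S)/(2R,4R)-2-(3,4-dihydroxyphenyl)-4,7-dimethoxy-5-(methoxymethoxy)-8-(3-methylbut-2-en-1-yl)chromane (racemate of 10, 2,4-cis, one enantiomer drawn) | COc1cc(OCOC)c2c(c1CC=C(C)C)O[C@H](c1ccc(O)c(O)c1)C[C@@H]2OC
F2 | step 5 | racemic (2S,4S)/(2R,4R)-2-(3,4-diacetoxyphenyl)-4,7-dimethoxy-5-(methoxymethoxy)-8-(3-methylbut-2-en-1-yl)chromane (racemate of 11, 2,4-cis, one enantiomer drawn) | COc1cc(OCOC)c2c(c1CC=C(C)C)O[C@H](c1ccc(OC(C)=O)c(OC(C)=O)c1)C[C@@H]2OC
F3 | step 5 | racemic 2-(3,4-diacetoxyphenyl)-7-methoxy-5-(methoxymethoxy)-8-(3-methylbut-2-en-1-yl)chroman-4-ol (all stereoisomers, no centre defined) | COc1cc(OCOC)c2c(c1CC=C(C)C)OC(c1ccc(OC(C)=O)c(OC(C)=O)c1)CC2O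
F4 | step 5 | racemic 2-(3,4-diacetoxyphenyl)-7-methoxy-5-(methoxymethoxy)-8-(3-methylbut-2-en-1-yl)chroman-4-one (racemate of 13) | COc1cc(OCOC)c2c(c1CC=C(C)C)OC(c1ccc(OC(C)=O)c(OC(C)=O)c1)CC2=O
F5 | step 5 | (2R,4R)-2-(3,4-diacetoxyphenyl)-7-methoxy-5-(methoxymethoxy)-8-(3-methylbut-2-en-1-yl)chroman-4-ol (2,4-cis) | COc1cc(OCOC)c2c(c1CC=C(C)C)O[C@@H](c1ccc(OC(C)=O)c(OC(C)=O)c1)C[C@H]2O
F6 | step 3 | 2,6-dihydroxy-4-methoxybenzaldehyde | COc1cc(O)c(C=O)c(O)c1
F7 | step 3 | 2-hydroxy-4-methoxy-6-(methoxymethoxy)benzaldehyde | COc1cc(O)c(C=O)c(OCOC)c1
F8 | step 3 | 4-methoxy-2-(methoxymethoxy)-6-[(2-methylbut-3-yn-2-yl)oxy]benzaldehyde | COc1cc(OCOC)c(C=O)c(OC(C)(C)C#C)c1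
F9 | step 3 | 4-methoxy-2-(methoxymethoxy)-6-[(2-methylbut-3-en-2-yl)oxy]benzaldehyde | COc1cc(OCOC)c(C=O)c(OC(C)(C)C=C)c1
F0 | step 7 | none | none
F10 | step 9 | (2S)-2-(3,4-dihydroxyphenyl)-7-methoxy-5-(methoxymethoxy)-8-(3-methylbut-2-en-1-yl)chroman-4-one | COc1cc(OCOC)c2c(c1CC=C(C)C)O[C@H](c1ccc(O)c(O)c1)CC2=O
A1 | alternative 1 | (2S)-2-[3,4-bis(methoxymethoxy)phenyl]-5-hydroxy-7-methoxy-8-(3-methylbut-2-en-1-yl)chroman-4-one | COc1cc(O)c2c(c1CC=C(C)C)O[C@H](c1ccc(OCOC)c(OCOC)c1)CC2=O
A2 | alternative 1 | (2S)-2-[3,4-bis(methoxymethoxy)phenyl]-5-(phenylsulfinyl)-2,3-dihydro-4H-pyran-4-one (configuration at sulfur not specified) | O=C1C[C@@H](c2ccc(OCOC)c(OCOC)c2)OC=C1S(=O)c1ccccc1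
A3 | alternative 1 | 1,3-dimethoxy-7-methyl-1-(trimethylsilyloxy)octa-1,3,6-triene (double-bond geometry not specified) | COC(O[Si](C)(C)C)=CC(OC)=CCC=C(C)C
A4 | alternative 2 | (2S)-2-[3,4-bis(tert-butyldimethylsilyloxy)phenyl]-7-methoxy-8-(3-methylbut-2-en-1-yl)-5-(triisopropylsilyloxy)chroman-4-one | COc1cc(O[Si](C(C)C)(C(C)C)C(C)C)c2c(c1CC=C(C)C)O[C@H](c1ccc(O[Si](C)(C)C(C)(C)C)c(O[Si](C)(C)C(C)(C)C)c1)CC2=O
A5 | alternative 2 | 1-[2-{[3,4-bis(tert-butyldimethylsilyloxy)benzyl]oxy}-4-methoxy-3-(3-methylbut-2-en-1-yl)-6-(triisopropylsilyloxy)phenyl]-2-diazoethan-1-one | COc1cc(O[Si](C(C)C)(C(C)C)C(C)C)c(C(=O)C=[N+]=[N-])c(OCc2ccc(O[Si](C)(C)C(C)(C)C)c(O[Si](C)(C)C(C)(C)C)c2)c1CC=C(C)C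
A6 | alternative 3 | (2S)-2-(3,4-diacetoxyphenyl)-5,7-dimethoxy-8-(3-methylbut-2-en-1-yl)chroman-4-one | COc1cc(OC)c2c(c1CC=C(C)C)O[C@H](c1ccc(OC(C)=O)c(OC(C)=O)c1)CC2=O
A7 | alternative 3 | (3S)-3-(3,4-diacetoxyphenyl)-3-[3,5-dimethoxy-2-(3-methylbut-2-en-1-yl)phenoxy]propanoic acid | COc1cc(OC)c(CC=C(C)C)c(O[C@@H](CC(=O)O)c2ccc(OC(C)=O)c(OC(C)=O)c2)c1
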